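## Analysis of the target

The target is a linear tridepside: three benzene rings joined by two aryl ester bonds, with no fused rings and no stereocentre, so there is no relative or absolute configuration to control. Ring A is an orsellinic acid unit (free carboxyl on C1, hydroxyl on C2, methyl on C6) acylated on O4 by ring B. Ring B is a second orsellinate (chelated hydroxyl on C2, methyl on C6) acylated on O4 by ring C, a 2,4,5-trihydroxy-6-methylbenzoyl group. Both ester carbonyls sit between two ortho substituents, so each depside bond joins a hindered acyl group to a phenol. The sensitive groups are the two aryl esters (cleaved or transesterified by hydroxide, alkoxide and amines), the salicylic acid of ring A (prone to decarboxylation in hot acid), and ring C, whose 2- and 5-hydroxyls form a hydroquinone pair open to air oxidation. The difficulty is order and differentiation: of eight oxygen functions only O4 of ring A and O4 of ring B may be acylated, and the final unmasking must be neutral. The strategy rests on ring B: its C2 hydroxyl next to the C1 carbonyl, its C4 oxygen meta to that hydroxyl and its C6 methyl are what a ketene carbonyl, an alkoxyacetylene and a 3-methyl vinylketene deliver when a benzene ring is assembled from them. Ring B can therefore be grown on the ester oxygen of ring A with its two oxygens already distinguished.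

## Retrosynthetic reasoning

**32 to 31.** The last operation must be neutral, because 32 carries two aryl esters, a salicylic acid and an oxidizable ring C. All five masking groups of 31 (four aryl benzyl ethers and the benzyl ester) are benzylic C–O bonds, so one hydrogenolysis cuts them together.

**31 to 21 and 29.** The ester C–O bond between the ring C carbonyl and O4 of ring B is cut. This bond can be made last without further protection: in 21 the 4-hydroxyl of ring B is free, while the 2-hydroxyl is held in a hydrogen bond to the adjacent ester carbonyl. The forward step must deliver the hindered, electron-rich acyl group of 29, through mixed anhydride 30, to that one oxygen.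

**21 to 20.** O4 of ring B is traced back to a tert-butyl ether, which acid removes while benzyl ethers, the benzyl ester and the aryl ester remain. The tert-butoxy group is also exactly what the next disconnection leaves on C4.

**20 to 10 and 15 (key disconnection).** Ring B is taken apart at C2–C3, C4–C5 and C1–C2. C2 with its hydroxyl comes from a ketene carbonyl, C3 and C4 with the tert-butoxy group from ynol ether 15, and C5, C6 (with the methyl) and C1 (with the ester to ring A) from the vinyl part of vinylketene 16, which acid chloride 10 releases on 1,4-dehydrochlorination. Cutting here rather than at the A–B ester means that this ester never has to be formed from a 2,6-disubstituted benzoic acid, and O2 and O4 of ring B differ from the moment the ring exists. The forward cascade (16, cyclobutenone 17, dienylketene 18, dienone 19) needs a [2+2] addition of the correct orientation and a six-electron closure that outrun any reaction of the ketene with itself or with its own ester.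

**10 to 9, then 9 to 6 and 8, then 8 to 7.** The acid chloride comes from acid 9, which is cut at the ester C–O bond between O4 of ring A and the saturated carbonyl. Anhydride 8 is the right acyl donor: its ring holds the two carbonyl-bearing arms cis, which gives 9 and 10 the Z geometry, and its unconjugated carbonyl is the more electrophilic. 8 is the cyclodehydration product of diacid 7.

**15 to 13 to 11.** The ynol ether is released from dichlorovinyl ether 13 by double dehalogenation through acetylide 14. 13 arises from 11 by elimination to 12 and addition of the alkoxide that caused the elimination.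

**6 to 5, 4, 3, 1 and 2.** Phenol 6 needs O4 free and both O2 and the carboxyl benzylated. Direct benzylation of 1 would go to O4 before O2, so the carboxyl is benzylated first (3), O4 is held as a silyl ether (4, 5) while 2 alkylates the chelated O2, and the silyl group is then removed.

**29 to 28, 26, 25, 23, 22 and 2.** The carboxyl of 29 is taken back to aldehyde 28, and the formyl group to an aromatic C–H of 26, the position para to one benzyloxy group and ortho to the methyl. The C5 oxygen of ring C sits where the formyl group of 23 was: oxidative aryl migration converts that aldehyde into phenol 25 through formate 24. 23 is the dibenzyl ether of 22, made with two equivalents of 2.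

## Alternatives that were turned down

**Alternative 1:** Ring A is cut at C2–C3 and C1–C6, which turns it into a 2-pyranone diene and a push–pull alkyne.
- Forward step: the 4-hydroxyl of 4-hydroxy-6-methyl-2H-pyran-2-one A4 would carry the complete benzyl-protected B–C acyl unit as enol ester A2. Heating A2 with benzyl 3-methoxyprop-2-ynoate A3 would give a Diels–Alder adduct in which the alkoxy-bearing alkyne carbon is bonded to C3 of the pyranone and the ester-bearing carbon to C6. The bridged lactone then decarboxylates to arene A1.
- For: A4 is cheap, ring A arrives with its carboxyl at the right oxidation level, and the step joins two large pieces late. On convergence it is stronger than the chosen route, whose longest sequence runs through ring A.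
- Against: pyranone–alkyne cycloadditions need long heating well above 150 °C. A3 is a weak dienophile because its donor oxygen raises the LUMO. A2 is an enol ester of a vinylogous acid, so it is an acyl donor that can shed or shift its cargo under such conditions.
- Against, end game: O2 of ring A emerges as a methyl ether. Removing it needs a boron trihalide, which also strips benzyl ethers and threatens both aryl esters, so the finish is harsher than a hydrogenolysis.
- Comparison: the acyl part of A2 must still be made by classical depside chemistry, and the uncertain step comes last with the most material at stake. The chosen route runs its pericyclic step at or below 80 °C on a small precursor and ends with a neutral deprotection.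

**Alternative 2:** Ring B is cut at its ester C–O bond to ring A and at C1–C6, back to a linear triketo ester.
- Forward step: thermolysis of dioxinone A6 releases an acylketene that the 4-hydroxyl of 3 captures to give aryl trioxooctanoate A7. Aldol condensation of C2 onto the C7 ketone, dehydration and enolization then give didepside A5.
- For: this biomimetic resorcylate construction is well precedented for alkyl esters, needs no protection of ring A beyond the benzyl ester, forms the A–B ester before ring B as the chosen route does, and is shorter. On precedent and step count it is at least as strong as the chosen plan.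
- Against: A7 is an aryl ester, and aryloxide leaves far more readily than alkoxide. Under the basic aldol conditions the C5 enol oxygen can lactonize onto the ester carbonyl and expel the ring A phenol, undoing the key bond. The acylketene must also choose the 4-hydroxyl of 3 over the chelated 2-hydroxyl and over the enols of its own chain. A5 then carries three free phenols, two of them chelated, so the ring C acylation rests on reactivity differences alone.
- Comparison: the chosen strategy offers ring closure by neutral thermal electrocyclization, with no enolate generated beside the aryl ester, and a ring B whose O4 is masked and distinct from O2 from the start.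

**Alternative 3:** Ring C is cut at C1–C2 and C5–C6 into a four-carbon oxygenated diene and the two ynoate carbons that become C1 and C6.
- Forward step: the terminal carbon of diene A9 adds in conjugate fashion to the β-carbon of ynoate A10 (C5–C6). The resulting anion closes on the ketene acetal carbon (C1–C2), and elimination of the silylated methoxy group aromatizes ring C to A8.
- For: the awkward 2,4,5-trioxygenated, 6-methylated ring C is built in one step from acyclic parts, whereas the chosen route spends five steps on acid 29. On this point the alternative is clearly stronger.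
- Against: cyclizations of 1,3-bis(silyloxy)dienes go well with reactive electrophiles, but a β-methyl ynoate is a sluggish acceptor. The 4-alkoxy substituent makes the diene terminus hindered and geometrically ill-defined. Lewis acid activation strong enough to force the addition would endanger the aryl ester of A10, itself an acyl donor toward the silyl enol ether.
- Comparison: the step comes last, on a substrate that already contains rings A and B joined by conventional esterification, so ring B, the structural feature that invites annulation, goes unused. The chosen route keeps the uncertain step early, on inexpensive material, and attaches ring C by a depside esterification of known type.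

Key step: step 10

## Route

Assumptions:
- In each benzoyl ring, C1 is the carbon bearing the carboxyl carbon, C2 the chelated hydroxyl and C6 the methyl.
- Commercial 7 is taken as an E/Z mixture that converges on 8.
- 1 and 22 are taken as catalogue compounds.

Step 1
Reactants: 1 orsellinic acid (2,4-dihydroxy-6-methylbenzoic acid); 2 benzyl bromide
Product: 3 benzyl 2,4-dihydroxy-6-methylbenzoate
Conditions: KHCO3, DMF, 20 °C
Reagents that add atoms: none
Why: Carboxylate O-alkylation; hydrogencarbonate ionizes only the carboxylic acid, so both phenols stay free, and the low temperature avoids decarboxylation of the β-resorcylic acid.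

Step 2
Reactants: 3 benzyl 2,4-dihydroxy-6-methylbenzoate
Product: 4 benzyl 2-hydroxy-6-methyl-4-[(triisopropylsilyl)oxy]benzoate
Conditions: i-Pr3SiCl, imidazole, CH2Cl2, 0 → 20 °C
Reagents that add atoms: triisopropylsilyl chloride, CC(C)[Si](Cl)(C(C)C)C(C)C
Why: Selective silylation of the free 4-hydroxyl; the 2-hydroxyl is hydrogen-bonded to the ester carbonyl and crowded by it, so the bulky silyl chloride should leave it alone.

Step 3
Reactants: 4 benzyl 2-hydroxy-6-methyl-4-[(triisopropylsilyl)oxy]benzoate; 2 benzyl bromide
Product: 5 benzyl 2-(benzyloxy)-6-methyl-4-[(triisopropylsilyl)oxy]benzoate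
Conditions: K2CO3, DMF, 40 °C
Reagents that add atoms: none
Why: Williamson etherification of the chelated phenol; the triisopropylsilyl ether is chosen because it should withstand carbonate in DMF where smaller aryl silyl ethers are transferred or cleaved.

Step 4
Reactants: 5 benzyl 2-(benzyloxy)-6-methyl-4-[(triisopropylsilyl)oxy]benzoate
Product: 6 benzyl 2-(benzyloxy)-4-hydroxy-6-methylbenzoate
Conditions: Bu4NF, AcOH, THF, 0 °C
Reagents that add atoms: none
Why: Fluoride-induced cleavage of the aryl silyl ether; acetic acid buffers the phenoxide so that the benzyl ester is not attacked.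

Step 5
Reactants: 7 3-methylglutaconic acid
Product: 8 3-methylglutaconic anhydride (4-methyl-2H-pyran-2,6(3H)-dione)
Conditions: AcCl, reflux; then evaporation
Reagents that add atoms: none
Why: Cyclodehydration of a 1,5-diacid; the E and Z acids interconvert by 1,3-proton shift across the three-carbon system under the acidic conditions and only the Z form can close, so the mixture should converge on the six-membered anhydride.

Step 6
Reactants: 6 benzyl 2-(benzyloxy)-4-hydroxy-6-methylbenzoate; 8 3-methylglutaconic anhydride
Product: 9 (2Z)-5-[3-(benzyloxy)-4-(benzyloxycarbonyl)-5-methylphenoxy]-3-methyl-5-oxopent-2-enoic acid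
Conditions: toluene, 90 °C, no base
Reagents that add atoms: none
Why: Ring opening of a cyclic anhydride by a phenol at the carbonyl next to CH2, which is not conjugated with the alkene and is the more electrophilic; the ring geometry leaves the acid cis to the CH2 arm (Z). Base is omitted because it would only deprotonate the acidic anhydride to an unreactive enolate and would let the product carboxylate expel the phenol again.

Step 7
Reactants: 9 (2Z)-5-[3-(benzyloxy)-4-(benzyloxycarbonyl)-5-methylphenoxy]-3-methyl-5-oxopent-2-enoic acid
Product: 10 3-(benzyloxy)-4-(benzyloxycarbonyl)-5-methylphenyl (3Z)-5-chloro-3-methyl-5-oxopent-3-enoate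
Conditions: (COCl)2, DMF (cat.), CH2Cl2, 0 °C; evaporation below 10 °C; used at once
Reagents that add atoms: oxalyl chloride, ClC(=O)C(=O)Cl
Why: Standard conversion of a carboxylic acid into its chloride with volatile by-products only; benzyl ethers and both esters are inert, and the cold, base-free handling is meant to keep the cis ester from closing onto the new acyl chloride.

Step 8
Reactants: 11 trichloroethylene
Product: 13 (E)-1-(tert-butoxy)-1,2-dichloroethene, via dichloroacetylene 12 (not isolated)
Conditions: KOt-Bu, THF, −40 → 20 °C
Reagents that add atoms: potassium tert-butoxide, CC(C)(C)[O-].[K+]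
Why: Base-induced elimination to dichloroacetylene and anti addition of tert-butoxide across it, the established entry to 1,2-dichlorovinyl ethers; the hazardous alkyne 12 is formed and consumed in solution under argon.

Step 9
Reactants: 13 (E)-1-(tert-butoxy)-1,2-dichloroethene
Product: 15 tert-butoxyacetylene (tert-butyl ethynyl ether), via lithium acetylide 14 (not isolated)
Conditions: n-BuLi (2.2 equiv), Et2O, −78 → −40 °C; H2O, −78 °C; cold distillation, stored at −20 °C
Reagents that add atoms: none
Why: Deprotonation and loss of LiCl give the chloroalkynyl ether, chlorine–lithium exchange gives acetylide 14, and protonation gives the terminal ynol ether. 15 is kept cold because it loses isobutene by retro-ene reaction on warming.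

Step 10
Reactants: 10 3-(benzyloxy)-4-(benzyloxycarbonyl)-5-methylphenyl (3Z)-5-chloro-3-methyl-5-oxopent-3-enoate; 15 tert-butoxyacetylene
Product: 20 benzyl 2-(benzyloxy)-4-{[4-(tert-butoxy)-2-hydroxy-6-methylbenzoyl]oxy}-6-methylbenzoate, via vinylketene 16 (not isolated), via cyclobutenone 17 (not isolated), via dienylketene 18 (not isolated), via cyclohexadienone 19 (not isolated)
Conditions: 15 (3 equiv), Et3N (1.05 equiv, added over 2 h), toluene, 0 → 20 °C; volatiles (excess 15, Et3N) removed at 20 °C; toluene, 80 °C
Reagents that add atoms: none
Why: Proposed new method: 1,4-dehydrochlorination of the Z acid chloride 10 by Et3N should give vinylketene 16, with allylic 1,3-strain against the cis chlorocarbonyl group turning the aryloxycarbonyl group to the methyl side, so that the new C=C is E and the ester cannot reach the ketene carbon. The nucleophilic CH carbon of ynol ether 15 then bonds to the ketene carbonyl carbon and the oxocarbenium carbon closes on the ketene α-carbon, a [2+2] cycloaddition whose orientation is fixed by ynol ether polarity and which forms C2–C3 and C4–C5 in cyclobutenone 17. At 80 °C 17 should open by reversible four-electron conrotatory cleavage to dienylketene 18; only the isomer with the butenoate arm turned toward the ketene reacts on, and it closes ring B by thermal six-electron disrotatory electrocyclization (bond C1–C2), the E ester lying outside the forming ring. Dienone 19 enolizes at once to the chelated phenol 20, so the ketene oxygen becomes the 2-hydroxyl and the ynol ether oxygen the 4-oxygen; the sp3 centres of 17 and 19 are transient and no stereocentre remains. The closest known reaction type is the Danheiser benzannulation of vinylketenes (released from cyclobutenones or diazo ketones) with alkoxyacetylenes, together with the [2+2] addition of ketenes made from acid chlorides and Et3N to alkoxyacetylenes; new here is the amine route to an ester-bearing vinylketene. Chemoselectivity rests on slow addition of Et3N into an excess of 15, which keeps 16 dilute against dimerization, on the cold first stage, which spares 15 from retro-ene loss of isobutene, and on removal of excess 15 and amine before heating.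

Step 11
Reactants: 20 benzyl 2-(benzyloxy)-4-{[4-(tert-butoxy)-2-hydroxy-6-methylbenzoyl]oxy}-6-methylbenzoate
Product: 21 benzyl 2-(benzyloxy)-4-[(2,4-dihydroxy-6-methylbenzoyl)oxy]-6-methylbenzoate
Conditions: CF3CO2H, Et3SiH, CH2Cl2, 0 °C
Reagents that add atoms: none
Why: Acidolysis of an aryl tert-butyl ether; the silane reduces the tert-butyl cation so that it cannot alkylate the resorcinol ring, and benzyl ethers, the benzyl ester and the aryl ester should survive cold dilute acid.

Step 12
Reactants: 22 2,4-dihydroxy-6-methylbenzaldehyde; 2 benzyl bromide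
Product: 23 2,4-bis(benzyloxy)-6-methylbenzaldehyde
Conditions: BnBr (2.2 equiv in all), K2CO3 (2.5 equiv), DMF, 60 °C
Reagents that add atoms: benzyl bromide (second equivalent), BrCc1ccccc1
Why: Double Williamson etherification that consumes two equivalents of benzyl bromide, one for each phenol; the free 4-hydroxyl alkylates first, and warming is needed for the 2-hydroxyl chelated to the aldehyde.

Step 13
Reactants: 23 2,4-bis(benzyloxy)-6-methylbenzaldehyde
Product: 25 2,4-bis(benzyloxy)-6-methylphenol, via aryl formate 24 (not isolated)
Conditions: mCPBA, CH2Cl2, 0 → 20 °C; aqueous NaHCO3 wash; then K2CO3 (cat.), MeOH, 20 °C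
Reagents that add atoms: 3-chloroperoxybenzoic acid, OOC(=O)c1cccc(Cl)c1
Why: Baeyer–Villiger oxidation of an electron-rich benzaldehyde, in which the dialkoxyaryl group migrates in preference to hydrogen, followed by methanolysis of the formate; this puts the future C5 oxygen of ring C where the formyl group was.

Step 14
Reactants: 25 2,4-bis(benzyloxy)-6-methylphenol; 2 benzyl bromide
Product: 26 1,2,5-tris(benzyloxy)-3-methylbenzene
Conditions: K2CO3, DMF, 60 °C
Reagents that add atoms: none
Why: Williamson etherification of a phenol flanked by a methyl and a benzyloxy group, which should still alkylate cleanly with a primary benzylic bromide.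

Step 15
Reactants: 26 1,2,5-tris(benzyloxy)-3-methylbenzene
Product: 28 2,4,5-tris(benzyloxy)-6-methylbenzaldehyde, via iminium salt 27 (not isolated)
Conditions: POCl3, DMF, 0 → 70 °C; then H2O
Reagents that add atoms: N,N-dimethylformamide, CN(C)C=O; water, O
Why: Vilsmeier–Haack formylation; attack is expected at C4 of 26, para to the 1-benzyloxy group and ortho to the 5-benzyloxy group and the methyl, rather than at C6 between two benzyloxy groups, as in the formylation of orcinol diethers.

Step 16
Reactants: 28 2,4,5-tris(benzyloxy)-6-methylbenzaldehyde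
Product: 29 2,4,5-tris(benzyloxy)-6-methylbenzoic acid
Conditions: NaClO2, NaH2PO4, 2-methyl-2-butene, t-BuOH/THF/H2O, 20 °C
Reagents that add atoms: sodium chlorite, [Na+].[O-]Cl=O
Why: Pinnick oxidation, which tolerates hindered aromatic aldehydes and benzyl ethers; excess alkene scavenges hypochlorous acid before it can chlorinate the electron-rich ring.

Step 17
Reactants: 21 benzyl 2-(benzyloxy)-4-[(2,4-dihydroxy-6-methylbenzoyl)oxy]-6-methylbenzoate; 29 2,4,5-tris(benzyloxy)-6-methylbenzoic acid
Product: 31 benzyl 2-(benzyloxy)-4-[(2-hydroxy-6-methyl-4-{[2,4,5-tris(benzyloxy)-6-methylbenzoyl]oxy}benzoyl)oxy]-6-methylbenzoate, via mixed anhydride 30 (not isolated)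
Conditions: (CF3CO)2O, toluene, 20 °C
Reagents that add atoms: none
Why: Depside esterification through the mixed trifluoroacetic anhydride 30, which ionizes easily to an acylium ion because the aryl group is trialkoxylated and doubly ortho-substituted. The free 4-hydroxyl of ring B should react, while the 2-hydroxyl is held by its hydrogen bond to the ester carbonyl and crowded by it.

Step 18
Reactants: 31 benzyl 2-(benzyloxy)-4-[(2-hydroxy-6-methyl-4-{[2,4,5-tris(benzyloxy)-6-methylbenzoyl]oxy}benzoyl)oxy]-6-methylbenzoate
Product: 32 2-hydroxy-4-[(2-hydroxy-6-methyl-4-{[2,4,5-trihydroxy-6-methylbenzoyl]oxy}benzoyl)oxy]-6-methylbenzoic acid (CNP0248995.0)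
Conditions: H2 (1 atm), Pd/C (10% Pd), EtOAc, 20 °C; filtration under argon
Reagents that add atoms: none
Why: Hydrogenolysis of four aryl benzyl ethers and the benzyl ester under neutral conditions, which should leave both aryl esters intact; a non-alcoholic solvent avoids transesterification and the inert work-up protects the hydroquinone-type ring C.

## Compound list

1 | orsellinic acid (2,4-dihydroxy-6-methylbenzoic acid) | Cc1cc(O)cc(O)c1C(=O)O | starting material
2 | benzyl bromide | BrCc1ccccc1 | starting material
3 | benzyl 2,4-dihydroxy-6-methylbenzoate | Cc1cc(O)cc(O)c1C(=O)OCc1ccccc1 | intermediate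
4 | benzyl 2-hydroxy-6-methyl-4-[(triisopropylsilyl)oxy]benzoate | Cc1cc(O[Si](C(C)C)(C(C)C)C(C)C)cc(O)c1C(=O)OCc1ccccc1 | intermediate
5 | benzyl 2-(benzyloxy)-6-methyl-4-[(triisopropylsilyl)oxy]benzoate | Cc1cc(O[Si](C(C)C)(C(C)C)C(C)C)cc(OCc2ccccc2)c1C(=O)OCc1ccccc1 | intermediate
6 | benzyl 2-(benzyloxy)-4-hydroxy-6-methylbenzoate | Cc1cc(O)cc(OCc2ccccc2)c1C(=O)OCc1ccccc1 | intermediate
7 | 3-methylglutaconic acid (E/Z mixture) | CC(CC(=O)O)=CC(=O)O | starting material
8 | 3-methylglutaconic anhydride (4-methyl-2H-pyran-2,6(3H)-dione) | CC1=CC(=O)OC(=O)C1 | intermediate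
9 | (2Z)-5-[3-(benzyloxy)-4-(benzyloxycarbonyl)-5-methylphenoxy]-3-methyl-5-oxopent-2-enoic acid | OC(=O)/C=C(C)\CC(=O)Oc1cc(C)c(C(=O)OCc2ccccc2)c(OCc2ccccc2)c1 | intermediate
10 | 3-(benzyloxy)-4-(benzyloxycarbonyl)-5-methylphenyl (3Z)-5-chloro-3-methyl-5-oxopent-3-enoate | ClC(=O)/C=C(C)\CC(=O)Oc1cc(C)c(C(=O)OCc2ccccc2)c(OCc2ccccc2)c1 | intermediate
11 | trichloroethylene | ClC=C(Cl)Cl | starting material
12 | dichloroacetylene | ClC#CCl | intermediate (not isolated)
13 | (E)-1-(tert-butoxy)-1,2-dichloroethene | Cl/C=C(/Cl)OC(C)(C)C | intermediate
14 | (tert-butoxyethynyl)lithium | [Li]C#COC(C)(C)C | intermediate (not isolated)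
15 | tert-butoxyacetylene (tert-butyl ethynyl ether) | C#COC(C)(C)C | intermediate
16 | 3-(benzyloxy)-4-(benzyloxycarbonyl)-5-methylphenyl (2E)-3-methyl-5-oxopenta-2,4-dienoate (vinylketene) | O=C=C/C(C)=C/C(=O)Oc1cc(C)c(C(=O)OCc2ccccc2)c(OCc2ccccc2)c1 | intermediate (not isolated)
17 | 3-(benzyloxy)-4-(benzyloxycarbonyl)-5-methylphenyl (2E)-3-[2-(tert-butoxy)-4-oxocyclobut-2-en-1-yl]but-2-enoate (racemic) | O=C1C=C(OC(C)(C)C)C1/C(C)=C/C(=O)Oc1cc(C)c(C(=O)OCc2ccccc2)c(OCc2ccccc2)c1 | intermediate (not isolated)
18 | 3-(benzyloxy)-4-(benzyloxycarbonyl)-5-methylphenyl (2E,4E)-5-(tert-butoxy)-3-methyl-7-oxohepta-2,4,6-trienoate (dienylketene) | O=C=C/C(OC(C)(C)C)=C\C(C)=C\C(=O)Oc1cc(C)c(C(=O)OCc2ccccc2)c(OCc2ccccc2)c1 | intermediate (not isolated)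
19 | 3-(benzyloxy)-4-(benzyloxycarbonyl)-5-methylphenyl 4-(tert-butoxy)-2-methyl-6-oxocyclohexa-2,4-diene-1-carboxylate (racemic) | CC1=CC(OC(C)(C)C)=CC(=O)C1C(=O)Oc1cc(C)c(C(=O)OCc2ccccc2)c(OCc2ccccc2)c1 | intermediate (not isolated)
20 | benzyl 2-(benzyloxy)-4-{[4-(tert-butoxy)-2-hydroxy-6-methylbenzoyl]oxy}-6-methylbenzoate | Cc1cc(OC(C)(C)C)cc(O)c1C(=O)Oc1cc(C)c(C(=O)OCc2ccccc2)c(OCc2ccccc2)c1 | intermediate
21 | benzyl 2-(benzyloxy)-4-[(2,4-dihydroxy-6-methylbenzoyl)oxy]-6-methylbenzoate | Cc1cc(O)cc(O)c1C(=O)Oc1cc(C)c(C(=O)OCc2ccccc2)c(OCc2ccccc2)c1 | intermediate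
22 | 2,4-dihydroxy-6-methylbenzaldehyde | Cc1cc(O)cc(O)c1C=O | starting material
23 | 2,4-bis(benzyloxy)-6-methylbenzaldehyde | Cc1cc(OCc2ccccc2)cc(OCc2ccccc2)c1C=O | intermediate
24 | 2,4-bis(benzyloxy)-6-methylphenyl formate | Cc1cc(OCc2ccccc2)cc(OCc2ccccc2)c1OC=O | intermediate (not isolated)
25 | 2,4-bis(benzyloxy)-6-methylphenol | Cc1cc(OCc2ccccc2)cc(OCc2ccccc2)c1O | intermediate
26 | 1,2,5-tris(benzyloxy)-3-methylbenzene | Cc1cc(OCc2ccccc2)cc(OCc2ccccc2)c1OCc1ccccc1 | intermediate
27 | N-{[2,4,5-tris(benzyloxy)-6-methylphenyl]methylidene}-N-methylmethanaminium dichlorophosphate | C[N+](C)=Cc1c(C)c(OCc2ccccc2)c(OCc2ccccc2)cc1OCc1ccccc1.[O-]P(=O)(Cl)Cl | intermediate (not isolated)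
28 | 2,4,5-tris(benzyloxy)-6-methylbenzaldehyde | O=Cc1c(C)c(OCc2ccccc2)c(OCc2ccccc2)cc1OCc1ccccc1 | intermediate
29 | 2,4,5-tris(benzyloxy)-6-methylbenzoic acid | OC(=O)c1c(C)c(OCc2ccccc2)c(OCc2ccccc2)cc1OCc1ccccc1 | intermediate
30 | 2,4,5-tris(benzyloxy)-6-methylbenzoic trifluoroacetic anhydride | FC(F)(F)C(=O)OC(=O)c1c(C)c(OCc2ccccc2)c(OCc2ccccc2)cc1OCc1ccccc1 | intermediate (not isolated)
31 | benzyl 2-(benzyloxy)-4-[(2-hydroxy-6-methyl-4-{[2,4,5-tris(benzyloxy)-6-methylbenzoyl]oxy}benzoyl)oxy]-6-methylbenzoate | Cc1cc(OC(=O)c2c(C)cc(OC(=O)c3c(OCc4ccccc4)cc(OCc4ccccc4)c(OCc4ccccc4)c3C)cc2O)cc(OCc2ccccc2)c1C(=O)OCc1ccccc1 | intermediate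
32 | 2-hydroxy-4-[(2-hydroxy-6-methyl-4-{[2,4,5-trihydroxy-6-methylbenzoyl]oxy}benzoyl)oxy]-6-methylbenzoic acid (CNP0248995.0) | Cc1cc(OC(=O)c2c(C)cc(OC(=O)c3c(O)cc(O)c(O)c3C)cc2O)cc(O)c1C(=O)O | target

## Step count and least certain steps

Total: 18 steps. Longest linear sequence: 10 steps (steps 1, 2, 3, 4, 6, 7, 10, 11, 17, 18).

**Step 10 (key step, Proposed new method).**
- Most likely failure: the vinylketene is lost before the ynol ether captures it. This can happen by dimerization, by amine-initiated oligomerization, or, to the extent that deprotonation places the ester cis to the ketenyl carbon, by closure of the ester carbonyl oxygen onto the ketene carbon. An ester-conjugated vinylketene generated with an amine has not been tested in this annulation.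
- Second failure: ring opening of 17 may need a temperature at which the tert-butyl enol ether loses its alkyl group.
- Fallback (known chemistry, from 4 and 6, returning at 21): hydrogenolysis of the benzyl ester of 4 (H2, Pd/C, EtOAc) gives 2-hydroxy-6-methyl-4-[(triisopropylsilyl)oxy]benzoic acid F1. Carbodiimide esterification of F1 with 6 (DCC, toluene, 20 °C) gives benzyl 2-(benzyloxy)-4-({2-hydroxy-6-methyl-4-[(triisopropylsilyl)oxy]benzoyl}oxy)-6-methylbenzoate F2. Desilylation (Bu4NF, AcOH, THF) gives 21. This is classical depside coupling and gives up the ring construction.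

**Step 7.**
- Most likely failure: cyclization of the cis-held ester carbonyl onto the newly activated acyl carbon, or expulsion of the ring A phenol by the activated carboxyl. The Z geometry keeps the two carbonyl groups within reach, and hydrogen chloride can catalyse the enolization that precedes closure.
- Fallback (from 9, returning at 16): the acid chloride is not made. 9 is activated in the annulation flask with 2-chloro-1-methylpyridinium iodide and Et3N in the presence of 15. The salt 2-({(2Z)-5-[3-(benzyloxy)-4-(benzyloxycarbonyl)-5-methylphenoxy]-3-methyl-5-oxopent-2-enoyl}oxy)-1-methylpyridin-1-ium iodide F3 forms and at once loses its γ-proton and the pyridone to give 16, a known way of generating ketenes from acids.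

**Step 6.**
- Most likely failure: slow or reversible addition of the phenol to an anhydride that is stabilized as its hydroxypyranone tautomer, or addition at the conjugated carbonyl. The latter would give the regioisomeric half ester, whose chloride would lead to a vinylketene with the ester cis to the ketenyl carbon.
- Fallback (from 6, returning at 9): 6 is acylated with bromoacetyl bromide (pyridine, CH2Cl2, 0 °C) to 3-(benzyloxy)-4-(benzyloxycarbonyl)-5-methylphenyl bromoacetate F4. Zinc insertion (Zn, THF) gives the Reformatsky reagent {2-[3-(benzyloxy)-4-(benzyloxycarbonyl)-5-methylphenoxy]-2-oxoethyl}zinc bromide F5. Negishi-type coupling (Pd(PPh3)4 cat., THF, 50 °C) of F5 with tert-butyl (2Z)-3-{[(trifluoromethyl)sulfonyl]oxy}but-2-enoate F6 should proceed with retention. F6 is made from tert-butyl acetoacetate with (CF3SO2)2O and aqueous LiOH. The coupling product is 1-tert-butyl 5-[3-(benzyloxy)-4-(benzyloxycarbonyl)-5-methylphenyl] (2Z)-3-methylpent-2-enedioate F7, and CF3CO2H (CH2Cl2, 0 °C) cleaves its tert-butyl ester to return 9.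

**Step 15.**
- Most likely failure: formylation at the position between the two benzyloxy groups, or a mixture, because both free ring positions are activated by two alkoxy groups and differ only in para versus ortho activation and in crowding.
- Fallback (from 22, returning at 28): Elbs persulfate oxidation of 22 (K2S2O8, aqueous KOH, 5 °C) introduces oxygen para to the 2-hydroxyl and gives potassium 3-formyl-4,6-dihydroxy-2-methylphenyl sulfate F8. Acid hydrolysis gives 2,4,5-trihydroxy-6-methylbenzaldehyde F9, which is benzylated at once with 2 (3.3 equiv, K2CO3, DMF) to 28. Regiochemistry then rests on the para preference of persulfate. The price is the modest efficiency usual for this oxidation and an air-sensitive triol.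

**Step 17.**
- Most likely failure: sluggish transfer of the doubly ortho-substituted acyl group, or competing trifluoroacetylation and acylation at the chelated 2-hydroxyl when the reaction is forced.
- Fallback (from 29, returning at 31): 29 is converted with (COCl)2 and DMF (cat.) into 2,4,5-tris(benzyloxy)-6-methylbenzoyl chloride F10. F10 acylates the 4-phenoxide of 21 (Et3N, 4-(dimethylamino)pyridine cat., CH2Cl2, 0 °C). This is a base-driven acyl substitution on an isolated acid chloride in place of the acid-driven acylium transfer.

## Further compounds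

F1 | step 10 | 2-hydroxy-6-methyl-4-[(triisopropylsilyl)oxy]benzoic acid | Cc1cc(O[Si](C(C)C)(C(C)C)C(C)C)cc(O)c1C(=O)O
F2 | step 10 | benzyl 2-(benzyloxy)-4-({2-hydroxy-6-methyl-4-[(triisopropylsilyl)oxy]benzoyl}oxy)-6-methylbenzoate | Cc1cc(O[Si](C(C)C)(C(C)C)C(C)C)cc(O)c1C(=O)Oc1cc(C)c(C(=O)OCc2ccccc2)c(OCc2ccccc2)c1
F3 | step 7 | 2-({(2Z)-5-[3-(benzyloxy)-4-(benzyloxycarbonyl)-5-methylphenoxy]-3-methyl-5-oxopent-2-enoyl}oxy)-1-methylpyridin-1-ium iodide | C[n+]1ccccc1OC(=O)/C=C(C)\CC(=O)Oc1cc(C)c(C(=O)OCc2ccccc2)c(OCc2ccccc2)c1.[I-]
F4 | step 6 | 3-(benzyloxy)-4-(benzyloxycarbonyl)-5-methylphenyl bromoacetate | BrCC(=O)Oc1cc(C)c(C(=O)OCc2ccccc2)c(OCc2ccccc2)c1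
F5 | step 6 | {2-[3-(benzyloxy)-4-(benzyloxycarbonyl)-5-methylphenoxy]-2-oxoethyl}zinc bromide | Br[Zn]CC(=O)Oc1cc(C)c(C(=O)OCc2ccccc2)c(OCc2ccccc2)c1
F6 | step 6 | tert-butyl (2Z)-3-{[(trifluoromethyl)sulfonyl]oxy}but-2-enoate | CC(C)(C)OC(=O)/C=C(C)\OS(=O)(=O)C(F)(F)F
F7 | step 6 | 1-tert-butyl 5-[3-(benzyloxy)-4-(benzyloxycarbonyl)-5-methylphenyl] (2Z)-3-methylpent-2-enedioate | CC(C)(C)OC(=O)/C=C(C)\CC(=O)Oc1cc(C)c(C(=O)OCc2ccccc2)c(OCc2ccccc2)c1
F8 | step 15 | potassium 3-formyl-4,6-dihydroxy-2-methylphenyl sulfate | Cc1c(OS(=O)(=O)[O-])c(O)cc(O)c1C=O.[K+]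
F9 | step 15 | 2,4,5-trihydroxy-6-methylbenzaldehyde | Cc1c(O)c(O)cc(O)c1C=O
F10 | step 17 | 2,4,5-tris(benzyloxy)-6-methylbenzoyl chloride | ClC(=O)c1c(C)c(OCc2ccccc2)c(OCc2ccccc2)cc1OCc1ccccc1
A1 | alternative 1 | benzyl 4-[(2-(benzyloxy)-6-methyl-4-{[2,4,5-tris(benzyloxy)-6-methylbenzoyl]oxy}benzoyl)oxy]-2-methoxy-6-methylbenzoate | Cc1cc(OC(=O)c2c(C)cc(OC(=O)c3c(OCc4ccccc4)cc(OCc4ccccc4)c(OCc4ccccc4)c3C)cc2OCc2ccccc2)cc(OC)c1C(=O)OCc1ccccc1
A2 | alternative 1 | 6-methyl-2-oxo-2H-pyran-4-yl 2-(benzyloxy)-6-methyl-4-{[2,4,5-tris(benzyloxy)-6-methylbenzoyl]oxy}benzoate | Cc1cc(OC(=O)c2c(C)cc(OC(=O)c3c(OCc4ccccc4)cc(OCc4ccccc4)c(OCc4ccccc4)c3C)cc2OCc2ccccc2)cc(=O)o1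
A3 | alternative 1 | benzyl 3-methoxyprop-2-ynoate | COC#CC(=O)OCc1ccccc1
A4 | alternative 1 | 4-hydroxy-6-methyl-2H-pyran-2-one (triacetic acid lactone) | Cc1cc(O)cc(=O)o1
A5 | alternative 2 | benzyl 4-[(2,4-dihydroxy-6-methylbenzoyl)oxy]-2-hydroxy-6-methylbenzoate | Cc1cc(O)cc(O)c1C(=O)Oc1cc(C)c(C(=O)OCc2ccccc2)c(O)c1
A6 | alternative 2 | 6-(2,4-dioxopentyl)-2,2-dimethyl-4H-1,3-dioxin-4-one | CC(=O)CC(=O)CC1=CC(=O)OC(C)(C)O1
A7 | alternative 2 | benzyl 2-hydroxy-6-methyl-4-[(3,5,7-trioxooctanoyl)oxy]benzoate | CC(=O)CC(=O)CC(=O)CC(=O)Oc1cc(C)c(C(=O)OCc2ccccc2)c(O)c1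
A8 | alternative 3 | benzyl 2-(benzyloxy)-4-[(2-(benzyloxy)-4-{[5-(benzyloxy)-2,4-dihydroxy-6-methylbenzoyl]oxy}-6-methylbenzoyl)oxy]-6-methylbenzoate | Cc1cc(OC(=O)c2c(C)cc(OC(=O)c3c(O)cc(O)c(OCc4ccccc4)c3C)cc2OCc2ccccc2)cc(OCc2ccccc2)c1C(=O)OCc1ccccc1
A9 | alternative 3 | 4-(benzyloxy)-1-methoxy-1,3-bis[(trimethylsilyl)oxy]buta-1,3-diene | COC(O[Si](C)(C)C)=CC(O[Si](C)(C)C)=COCc1ccccc1
A10 | alternative 3 | benzyl 2-(benzyloxy)-4-{[2-(benzyloxy)-4-(but-2-ynoyloxy)-6-methylbenzoyl]oxy}-6-methylbenzoate | CC#CC(=O)Oc1cc(C)c(C(=O)Oc2cc(C)c(C(=O)OCc3ccccc3)c(OCc3ccccc3)c2)c(OCc2ccccc2)c1
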